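**Retrosynthetic overview**

- The strategy rests on the aryl ether bond O1u–C8a-u of the upper pyran ring (u = upper, C4-linked flavan unit; l = lower, C6-linked unit): it touches none of C2u, C3u and C4u. It is therefore disconnected last, and the 2,3-cis-3,4-trans triad is built on an open chain and closed without breaking a bond to a stereocentre.
- The open-chain bromoarene 31 comes from chelation-controlled aryl Grignard addition (C2u), proline α-aminoxylation (C3u–O) and rhodium-catalysed asymmetric 1,4-addition of the lower-unit C6 boronic acid 17 to bromo-enal 21 (C4u–C6l).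
- Boronic acid 17 comes from a gallacetophenone chalcone: asymmetric epoxidation, phenol–epoxide cyclisation, ketone reduction and C3 oxidation/reduction to the all-cis 3,4-diol, with the C6l bromine installed before ring formation.
- Order of ring formation: lower pyran ring (step 6), then upper pyran ring (step 22); global hydrogenolysis last.

Key step: step 22

Remark: flavan numbering is used (O1, C2, C3, C4, C4a, C5–C8, C8a). Ar-l = (2R,3R,4R)-3,4,7,8-tetrakis(benzyloxy)-2-[4-(benzyloxy)phenyl]-3,4-dihydro-2H-chromen-6-yl (all-cis); Ar-u = 3,4-bis(benzyloxy)-2-bromophenyl.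
Assumption: the antipode of the diene ligand in step 16 that arylates the Re face of Cβ is assigned on a model enal before use, and the acid-catalysed ether formation in step 8 is taken to give the thermodynamically preferred 3,4-trans benzyl ether.

**Route**

Step 1
Reactants: 1 gallacetophenone (1-(2,3,4-trihydroxyphenyl)ethan-1-one)
Product: 2 1-[3,4-bis(benzyloxy)-2-hydroxyphenyl]ethan-1-one
Conditions: BnBr (2.1 equiv), K2CO3, acetone, reflux
Reagents that add atoms: benzyl bromide, BrCc1ccccc1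
Why: Williamson etherification; the 2-OH is hydrogen-bonded to the acetyl carbonyl and least nucleophilic, so only the 3- and 4-hydroxyls should be benzylated.

Step 2
Reactants: 2 1-[3,4-bis(benzyloxy)-2-hydroxyphenyl]ethan-1-one
Product: 3 1-[3,4-bis(benzyloxy)-5-bromo-2-hydroxyphenyl]ethan-1-one
Conditions: NBS, MeCN, 0 °C
Reagents that add atoms: N-bromosuccinimide, O=C1CCC(=O)N1Br
Why: Electrophilic aromatic bromination; C5 is para to the free phenol and the only activated open position, and it becomes C6 of the lower flavan unit.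

Step 3
Reactants: 3 1-[3,4-bis(benzyloxy)-5-bromo-2-hydroxyphenyl]ethan-1-one
Product: 4 1-[3,4-bis(benzyloxy)-5-bromo-2-(methoxymethoxy)phenyl]ethan-1-one
Conditions: NaH (1.1 equiv), MOMCl, DMF, 0 °C to rt
Reagents that add atoms: chloromethyl methyl ether, COCCl
Why: O-alkylation of the phenoxide (Williamson-type acetal formation) masks the phenol so that the later alkaline peroxide step cannot divert into Algar–Flynn–Oyamada cyclisation.

Step 4
Reactants: 4 1-[3,4-bis(benzyloxy)-5-bromo-2-(methoxymethoxy)phenyl]ethan-1-one; 5 4-(benzyloxy)benzaldehyde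
Product: 6 (E)-1-[3,4-bis(benzyloxy)-5-bromo-2-(methoxymethoxy)phenyl]-3-[4-(benzyloxy)phenyl]prop-2-en-1-one
Conditions: KOH, EtOH/THF, rt
Reagents that add atoms: none
Why: Claisen–Schmidt condensation; aldol addition and E1cB dehydration should give the E-chalcone, and the MOM and benzyl ethers are stable to hydroxide.

Step 5
Reactants: 6 (E)-chalcone
Product: 7 [3,4-bis(benzyloxy)-5-bromo-2-(methoxymethoxy)phenyl]{(2R,3S)-3-[4-(benzyloxy)phenyl]oxiran-2-yl}methanone (trans-epoxide)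
Conditions: immobilised poly-L-leucine, urea–H2O2, DBU, THF, rt
Reagents that add atoms: hydrogen peroxide (as its urea adduct), OO
Why: Juliá–Colonna asymmetric epoxidation (conjugate addition of hydroperoxide and ring closure inside the helical polypeptide); the L-configured catalyst should set Cα as R and Cβ as S, the future C3l and C2l.

Step 6
Reactants: 7 MOM-protected (2R,3S)-epoxy ketone
Product: 9 (2R,3R)-7,8-bis(benzyloxy)-2-[4-(benzyloxy)phenyl]-6-bromo-3-hydroxy-2,3-dihydro-4H-chromen-4-one (2,3-trans), via phenol epoxy ketone 8 (not isolated)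
Conditions: HCl (aq., cat.), MeOH/THF, 50 °C
Reagents that add atoms: none
Why: Acidic acetal cleavage followed by intramolecular epoxide opening: the freed phenol attacks the benzylic Cβ with inversion in a 6-endo closure to the 2,3-trans dihydroflavonol, and C3 is carried over unchanged from Cα.

Step 7
Reactants: 9 (2R,3R)-dihydroflavonol
Product: 10 (2R,3S,4R)-7,8-bis(benzyloxy)-2-[4-(benzyloxy)phenyl]-6-bromo-3,4-dihydro-2H-chromene-3,4-diol (2,3-trans-3,4-trans)
Conditions: NaBH4, MeOH/THF, 0 °C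
Reagents that add atoms: none
Why: Borohydride ketone reduction; axial hydride delivery to the half-chair should place the new 4-OH equatorial, cis to the 2-aryl group (4R).

Step 8
Reactants: 10 (2R,3S,4R)-diol
Product: 11 (2R,3S,4R)-4,7,8-tris(benzyloxy)-2-[4-(benzyloxy)phenyl]-6-bromo-3,4-dihydro-2H-chromen-3-ol
Conditions: BnOH (10 equiv), camphorsulfonic acid (cat.), 4 Å molecular sieves, CH2Cl2, rt
Reagents that add atoms: benzyl alcohol, OCc1ccccc1
Why: Acid-catalysed SN1 etherification of a flavan-3,4-diol; only the C4 hydroxyl ionises (the cation is stabilised by O1 and the 7-benzyloxy group), the 3-OH stays free, the 6-bromine blocks self-condensation, and reversible capture should favour the diequatorial 3,4-trans ether.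

Step 9
Reactants: 11 (2R,3S,4R)-4-O-benzyl-3-ol
Product: 12 (2R,4R)-4,7,8-tris(benzyloxy)-2-[4-(benzyloxy)phenyl]-6-bromo-2H-chromen-3(4H)-one (2-aryl and 4-benzyloxy cis)
Conditions: Dess–Martin periodinane, NaHCO3, CH2Cl2, rt
Reagents that add atoms: none
Why: Dess–Martin oxidation of the secondary alcohol under buffered, base-free conditions that should not epimerise C2 or C4 of the flavan-3-one.

Step 10
Reactants: 12 (2R,4R)-flavan-3-one
Product: 13 (2R,3R,4R)-4,7,8-tris(benzyloxy)-2-[4-(benzyloxy)phenyl]-6-bromo-3,4-dihydro-2H-chromen-3-ol (all-cis)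
Conditions: LiBH(s-Bu)3 (L-Selectride), THF, −78 °C
Reagents that add atoms: none
Why: Diastereoselective ketone reduction with a bulky hydride, which should attack the face opposite the cis-disposed 2-aryl and 4-benzyloxy groups and give the axial 3-OH (3R), as in the known catechin-to-epicatechin inversion.

Step 11
Reactants: 13 (2R,3R,4R)-all-cis 3-ol
Product: 14 (2R,3R,4R)-3,4,7,8-tetrakis(benzyloxy)-2-[4-(benzyloxy)phenyl]-6-bromo-3,4-dihydro-2H-chromene (all-cis)
Conditions: NaH, BnBr, n-Bu4NI (cat.), DMF, 0 °C to rt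
Reagents that add atoms: benzyl bromide, BrCc1ccccc1
Why: Williamson etherification of the remaining secondary alkoxide; no other acidic or electrophilic site is present.

Step 12
Reactants: 14 all-cis 6-bromoflavan
Product: 17 [(2R,3R,4R)-3,4,7,8-tetrakis(benzyloxy)-2-[4-(benzyloxy)phenyl]-3,4-dihydro-2H-chromen-6-yl]boronic acid, via aryllithium 15 (not isolated), via lithium triisopropoxyborate 16 (not isolated)
Conditions: n-BuLi, THF, −78 °C; B(Oi-Pr)3, −78 °C to rt; aq. NH4Cl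
Reagents that add atoms: triisopropyl borate, CC(C)OB(OC(C)C)OC(C)C; water, O
Why: Bromine–lithium exchange, borate formation and hydrolysis; the exchange is much faster at −78 °C than benzylic deprotonation and the aryllithium is trapped before it can rearrange.

Step 13
Reactants: 18 2-bromo-3-hydroxy-4-methoxybenzaldehyde
Product: 19 2-bromo-3,4-dihydroxybenzaldehyde
Conditions: BBr3, CH2Cl2, −78 to 0 °C; H2O
Reagents that add atoms: none
Why: Lewis acid cleavage of the aryl methyl ether (bromide attack on the O-methyl of the boron-complexed ether), needed because a methyl ether could not be removed from the final polyphenol.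

Step 14
Reactants: 19 2-bromo-3,4-dihydroxybenzaldehyde
Product: 20 3,4-bis(benzyloxy)-2-bromobenzaldehyde
Conditions: BnBr, K2CO3, DMF, rt
Reagents that add atoms: benzyl bromide, BrCc1ccccc1
Why: Williamson etherification of both phenols.

Step 15
Reactants: 20 3,4-bis(benzyloxy)-2-bromobenzaldehyde
Product: 21 (E)-3-[3,4-bis(benzyloxy)-2-bromophenyl]prop-2-enal
Conditions: Ph3P=CHCHO, toluene, 80 °C
Reagents that add atoms: (triphenylphosphoranylidene)acetaldehyde, O=CC=P(c1ccccc1)(c1ccccc1)c1ccccc1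
Why: Wittig olefination with a stabilised formylmethylene ylide, which should give the E-enal by two-carbon homologation.

Step 16
Reactants: 17 lower-unit boronic acid; 21 (E)-bromo-enal (slight excess)
Product: 22 (3S)-3-(Ar-u)-3-(Ar-l)propanal
Conditions: [RhCl(C2H4)2]2 (2.5 mol%), enantiopure 2,5-diphenylbicyclo[2.2.2]octa-2,5-diene (antipode selected for Re-face arylation), KOH (0.5 equiv), THF/MeOH/H2O, 50 °C
Reagents that add atoms: none
Why: Rhodium-catalysed asymmetric 1,4-addition of an arylboronic acid (Hayashi–Miyaura reaction): transmetalation to the diene-bound hydroxorhodium, ligand-controlled insertion of the enal with aryl delivery to the Re face of Cβ and protonolysis set C4u (3S), while monovalent rhodium leaves the aryl bromide untouched.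

Step 17
Reactants: 22 (3S)-3,3-diarylpropanal
Product: 25 (2R,3S)-3-(Ar-u)-3-(Ar-l)propane-1,2-diol, via aminoxy aldehyde 23 (not isolated), via aminoxy alcohol 24 (not isolated)
Conditions: L-proline (20 mol%), PhNO (1.1 equiv), CHCl3/DMSO, 0 °C; then NaBH4, EtOH, 0 °C; then AcOH, Zn dust, rt (one pot)
Reagents that add atoms: nitrosobenzene, O=Nc1ccccc1
Why: Proline-catalysed α-aminoxylation (enamine catalysis): the L-proline enamine attacks the nitroso oxygen through the carboxylic acid-bound transition state and sets the C3u oxygen as R under catalyst control; borohydride then secures the epimerisable aldehyde and zinc cleaves the N–O bond.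

Step 18
Reactants: 25 (2R,3S)-1,2-diol
Product: 26 (4R)-4-[(S)-(Ar-u)(Ar-l)methyl]-2-phenyl-1,3-dioxolane (mixture at the acetal carbon)
Conditions: PhCH(OMe)2, pyridinium p-toluenesulfonate (cat.), CH2Cl2, rt
Reagents that add atoms: benzaldehyde dimethyl acetal, COC(OC)c1ccccc1
Why: Transacetalisation of the 1,2-diol to the benzylidene acetal under a weak acid that should not ionise the C4l benzyl ether.

Step 19
Reactants: 26 benzylidene acetal
Product: 27 (2R,3S)-2-(benzyloxy)-3-(Ar-u)-3-(Ar-l)propan-1-ol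
Conditions: i-Bu2AlH, CH2Cl2, −78 to 0 °C; aq. potassium sodium tartrate
Reagents that add atoms: none
Why: Regioselective reductive opening of the benzylidene acetal: aluminium coordinates the less hindered primary oxygen, that C–O bond ionises and hydride reduces the oxocarbenium ion, which should leave the benzyl group on the C3u oxygen and free the primary alcohol.

Step 20
Reactants: 27 (2R,3S)-2-benzyloxy alcohol
Product: 28 (2R,3S)-2-(benzyloxy)-3-(Ar-u)-3-(Ar-l)propanal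
Conditions: Dess–Martin periodinane, NaHCO3, CH2Cl2, 0 °C to rt
Reagents that add atoms: none
Why: Dess–Martin oxidation of the primary alcohol under buffered conditions, which should give the α-benzyloxy aldehyde without epimerisation for immediate use.

Step 21
Reactants: 28 (2R,3S)-α-benzyloxy aldehyde; 29 1-(benzyloxy)-4-bromobenzene
Product: 31 (1R,2R,3S)-2-(benzyloxy)-1-[4-(benzyloxy)phenyl]-3-(Ar-u)-3-(Ar-l)propan-1-ol (1,2-syn), via arylmagnesium bromide 30 (not isolated)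
Conditions: 29, Mg, THF, 40 °C; then 28, MgBr2·OEt2, CH2Cl2, −78 °C; aq. NH4Cl
Reagents that add atoms: none
Why: Cram-chelate-controlled Grignard addition: magnesium bridges the carbonyl and α-benzyloxy oxygens and the aryl group should add to the face opposite the diarylmethyl substituent, giving the 1,2-syn alcohol (C2u, 1R) with C3u already benzylated.

Step 22
Reactants: 31 open-chain bromoarene (1R,2R,3S)
Product: 32 nona-O-benzyl ether of the target (upper unit 2R,3R, 2,3-cis-3,4-trans; lower unit 2R,3R,4R, all-cis)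
Conditions: CuI (20 mol%), 3,4,7,8-tetramethyl-1,10-phenanthroline (40 mol%), Cs2CO3, toluene, 110 °C, argon
Reagents that add atoms: none
Why: Cs2CO3 deprotonates the only free hydroxyl (C2u-OH) and the alkoxide binds phenanthroline-ligated monovalent copper; oxidative addition of the C8a-u–Br bond and C–O reductive elimination from the trivalent copper aryl alkoxide form O1u–C8a-u. The closest known reaction is the copper-catalysed Ullmann-type intramolecular O-arylation of secondary alcohols that gives chromans. The upper pyran ring closes as a six-membered ring through a seven-membered copper-containing metallacycle, the intramolecular setting compensating for a bromide flanked by the 8-benzyloxy group and the C4u branch. No stereocentre is formed: the C2u–O bond is never broken, so the syn C2u-OH/C3u-OBn pair should pass into the 2,3-cis ring with retention, and the 3,4-trans relation set in steps 16 and 17 is untouched. Only chemoselectivity is needed: the C3u oxygen is a benzyl ether, so the five-membered dihydrobenzofuran closure cannot occur, no other halide is present, and copper, unlike palladium, does not oxidise the benzylic alkoxide by beta-hydride elimination.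

Step 23
Reactants: 32 nona-O-benzyl dimer
Product: 33 (2R,3R,4S)-2-(4-hydroxyphenyl)-4-[(2R,3R,4R)-3,4,7,8-tetrahydroxy-2-(4-hydroxyphenyl)-3,4-dihydro-2H-chromen-6-yl]-3,4-dihydro-2H-chromene-3,7,8-triol (CNP0391561.1)
Conditions: H2 (1 atm), Pd(OH)2/C, THF/MeOH, rt
Reagents that add atoms: none
Why: Catalytic hydrogenolysis of the nine O–CH2Ph bonds under neutral conditions, under which the ring benzylic C–O bonds (C2–O1 of both units, C4l–O) should be cleaved much more slowly.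

**Compound list**

1 | gallacetophenone | CC(=O)c1ccc(O)c(O)c1O | starting material
2 | 1-[3,4-bis(benzyloxy)-2-hydroxyphenyl]ethan-1-one | CC(=O)c1ccc(OCc2ccccc2)c(OCc2ccccc2)c1O | intermediate
3 | 1-[3,4-bis(benzyloxy)-5-bromo-2-hydroxyphenyl]ethan-1-one | CC(=O)c1cc(Br)c(OCc2ccccc2)c(OCc2ccccc2)c1O | intermediate
4 | 1-[3,4-bis(benzyloxy)-5-bromo-2-(methoxymethoxy)phenyl]ethan-1-one | CC(=O)c1cc(Br)c(OCc2ccccc2)c(OCc2ccccc2)c1OCOC | intermediate
5 | 4-(benzyloxy)benzaldehyde | O=Cc1ccc(OCc2ccccc2)cc1 | starting material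
6 | (E)-1-[3,4-bis(benzyloxy)-5-bromo-2-(methoxymethoxy)phenyl]-3-[4-(benzyloxy)phenyl]prop-2-en-1-one | COCOc1c(C(=O)/C=C/c2ccc(OCc3ccccc3)cc2)cc(Br)c(OCc2ccccc2)c1OCc1ccccc1 | intermediate
7 | [3,4-bis(benzyloxy)-5-bromo-2-(methoxymethoxy)phenyl]{(2R,3S)-3-[4-(benzyloxy)phenyl]oxiran-2-yl}methanone | COCOc1c(C(=O)[C@@H]2O[C@H]2c4ccc(OCc3ccccc3)cc4)cc(Br)c(OCc2ccccc2)c1OCc1ccccc1 | intermediate
8 | [3,4-bis(benzyloxy)-5-bromo-2-hydroxyphenyl]{(2R,3S)-3-[4-(benzyloxy)phenyl]oxiran-2-yl}methanone | Oc1c(C(=O)[C@@H]2O[C@H]2c4ccc(OCc3ccccc3)cc4)cc(Br)c(OCc2ccccc2)c1OCc1ccccc1 | intermediate (not isolated)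
9 | (2R,3R)-7,8-bis(benzyloxy)-2-[4-(benzyloxy)phenyl]-6-bromo-3-hydroxy-2,3-dihydro-4H-chromen-4-one | O=C1[C@H](O)[C@@H](c2ccc(OCc3ccccc3)cc2)Oc2c1cc(Br)c(OCc1ccccc1)c2OCc1ccccc1 | intermediate
10 | (2R,3S,4R)-7,8-bis(benzyloxy)-2-[4-(benzyloxy)phenyl]-6-bromo-3,4-dihydro-2H-chromene-3,4-diol | O[C@H]1[C@H](O)[C@@H](c2ccc(OCc3ccccc3)cc2)Oc2c1cc(Br)c(OCc1ccccc1)c2OCc1ccccc1 | intermediate
11 | (2R,3S,4R)-4,7,8-tris(benzyloxy)-2-[4-(benzyloxy)phenyl]-6-bromo-3,4-dihydro-2H-chromen-3-ol | c1ccccc1CO[C@H]1[C@H](O)[C@@H](c2ccc(OCc3ccccc3)cc2)Oc2c1cc(Br)c(OCc1ccccc1)c2OCc1ccccc1 | intermediate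
12 | (2R,4R)-4,7,8-tris(benzyloxy)-2-[4-(benzyloxy)phenyl]-6-bromo-2H-chromen-3(4H)-one | c1ccccc1CO[C@H]1C(=O)[C@@H](c2ccc(OCc3ccccc3)cc2)Oc2c1cc(Br)c(OCc1ccccc1)c2OCc1ccccc1 | intermediate
13 | (2R,3R,4R)-4,7,8-tris(benzyloxy)-2-[4-(benzyloxy)phenyl]-6-bromo-3,4-dihydro-2H-chromen-3-ol (all-cis) | c1ccccc1CO[C@H]1[C@@H](O)[C@@H](c2ccc(OCc3ccccc3)cc2)Oc2c1cc(Br)c(OCc1ccccc1)c2OCc1ccccc1 | intermediate
14 | (2R,3R,4R)-3,4,7,8-tetrakis(benzyloxy)-2-[4-(benzyloxy)phenyl]-6-bromo-3,4-dihydro-2H-chromene (all-cis) | c1ccccc1CO[C@H]1[C@@H](OCc2ccccc2)[C@@H](c2ccc(OCc3ccccc3)cc2)Oc2c1cc(Br)c(OCc1ccccc1)c2OCc1ccccc1 | intermediate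
15 | 6-lithio analogue of 14 (Ar-l lithium) | c1ccccc1CO[C@H]1[C@@H](OCc2ccccc2)[C@@H](c2ccc(OCc3ccccc3)cc2)Oc2c1cc([Li])c(OCc1ccccc1)c2OCc1ccccc1 | intermediate (not isolated)
16 | lithium (Ar-l)triisopropoxyborate | c1ccccc1CO[C@H]1[C@@H](OCc2ccccc2)[C@@H](c2ccc(OCc3ccccc3)cc2)Oc2c1cc([B-](OC(C)C)(OC(C)C)OC(C)C)c(OCc1ccccc1)c2OCc1ccccc1.[Li+] | intermediate (not isolated)
17 | (Ar-l)boronic acid | c1ccccc1CO[C@H]1[C@@H](OCc2ccccc2)[C@@H](c2ccc(OCc3ccccc3)cc2)Oc2c1cc(B(O)O)c(OCc1ccccc1)c2OCc1ccccc1 | intermediate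
18 | 2-bromo-3-hydroxy-4-methoxybenzaldehyde | COc1ccc(C=O)c(Br)c1O | starting material
19 | 2-bromo-3,4-dihydroxybenzaldehyde | O=Cc1ccc(O)c(O)c1Br | intermediate
20 | 3,4-bis(benzyloxy)-2-bromobenzaldehyde | O=Cc1ccc(OCc2ccccc2)c(OCc2ccccc2)c1Br | intermediate
21 | (E)-3-[3,4-bis(benzyloxy)-2-bromophenyl]prop-2-enal | O=C/C=C/c1ccc(OCc2ccccc2)c(OCc2ccccc2)c1Br | intermediate
22 | (3S)-3-(Ar-u)-3-(Ar-l)propanal | O=CC[C@@H](c3cc4c(c(OCc5ccccc5)c3OCc5ccccc5)O[C@H](c3ccc(OCc5ccccc5)cc3)[C@H](OCc5ccccc5)[C@@H]4OCc5ccccc5)c2ccc(OCc5ccccc5)c(OCc5ccccc5)c2Br | intermediate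
23 | (2R,3S)-2-(anilinooxy)-3-(Ar-u)-3-(Ar-l)propanal | O=C[C@H](ONc1ccccc1)[C@@H](c3cc4c(c(OCc5ccccc5)c3OCc5ccccc5)O[C@H](c3ccc(OCc5ccccc5)cc3)[C@H](OCc5ccccc5)[C@@H]4OCc5ccccc5)c2ccc(OCc5ccccc5)c(OCc5ccccc5)c2Br | intermediate (not isolated)
24 | (2R,3S)-2-(anilinooxy)-3-(Ar-u)-3-(Ar-l)propan-1-ol | OC[C@H](ONc1ccccc1)[C@@H](c3cc4c(c(OCc5ccccc5)c3OCc5ccccc5)O[C@H](c3ccc(OCc5ccccc5)cc3)[C@H](OCc5ccccc5)[C@@H]4OCc5ccccc5)c2ccc(OCc5ccccc5)c(OCc5ccccc5)c2Br | intermediate (not isolated)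
25 | (2R,3S)-3-(Ar-u)-3-(Ar-l)propane-1,2-diol | OC[C@H](O)[C@@H](c3cc4c(c(OCc5ccccc5)c3OCc5ccccc5)O[C@H](c3ccc(OCc5ccccc5)cc3)[C@H](OCc5ccccc5)[C@@H]4OCc5ccccc5)c2ccc(OCc5ccccc5)c(OCc5ccccc5)c2Br | intermediate
26 | (4R)-4-[(S)-(Ar-u)(Ar-l)methyl]-2-phenyl-1,3-dioxolane (mixture at the acetal carbon) | c1ccccc1C1OC[C@H](O1)[C@@H](c3cc4c(c(OCc5ccccc5)c3OCc5ccccc5)O[C@H](c3ccc(OCc5ccccc5)cc3)[C@H](OCc5ccccc5)[C@@H]4OCc5ccccc5)c2ccc(OCc5ccccc5)c(OCc5ccccc5)c2Br | intermediate
27 | (2R,3S)-2-(benzyloxy)-3-(Ar-u)-3-(Ar-l)propan-1-ol | OC[C@H](OCc1ccccc1)[C@@H](c3cc4c(c(OCc5ccccc5)c3OCc5ccccc5)O[C@H](c3ccc(OCc5ccccc5)cc3)[C@H](OCc5ccccc5)[C@@H]4OCc5ccccc5)c2ccc(OCc5ccccc5)c(OCc5ccccc5)c2Br | intermediate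
28 | (2R,3S)-2-(benzyloxy)-3-(Ar-u)-3-(Ar-l)propanal | O=C[C@H](OCc1ccccc1)[C@@H](c3cc4c(c(OCc5ccccc5)c3OCc5ccccc5)O[C@H](c3ccc(OCc5ccccc5)cc3)[C@H](OCc5ccccc5)[C@@H]4OCc5ccccc5)c2ccc(OCc5ccccc5)c(OCc5ccccc5)c2Br | intermediate
29 | 1-(benzyloxy)-4-bromobenzene | Brc1ccc(OCc2ccccc2)cc1 | starting material
30 | [4-(benzyloxy)phenyl]magnesium bromide | Br[Mg]c1ccc(OCc2ccccc2)cc1 | intermediate (not isolated)
31 | (1R,2R,3S)-2-(benzyloxy)-1-[4-(benzyloxy)phenyl]-3-(Ar-u)-3-(Ar-l)propan-1-ol (1,2-syn) | c5ccccc5COc1ccc([C@@H](O)[C@H](OCc5ccccc5)[C@@H](c3cc4c(c(OCc5ccccc5)c3OCc5ccccc5)O[C@H](c3ccc(OCc5ccccc5)cc3)[C@H](OCc5ccccc5)[C@@H]4OCc5ccccc5)c2ccc(OCc5ccccc5)c(OCc5ccccc5)c2Br)cc1 | intermediate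
32 | nona-O-benzyl ether of 33 (upper unit 2R,3R, 2,3-cis-3,4-trans; lower unit 2R,3R,4R, all-cis) | c5ccccc5COc1ccc([C@H]2Oc3c(ccc(OCc5ccccc5)c3OCc5ccccc5)[C@H](c3cc4c(c(OCc5ccccc5)c3OCc5ccccc5)O[C@H](c3ccc(OCc5ccccc5)cc3)[C@H](OCc5ccccc5)[C@@H]4OCc5ccccc5)[C@H]2OCc5ccccc5)cc1 | intermediate
33 | (2R,3R,4S)-2-(4-hydroxyphenyl)-4-[(2R,3R,4R)-3,4,7,8-tetrahydroxy-2-(4-hydroxyphenyl)-3,4-dihydro-2H-chromen-6-yl]-3,4-dihydro-2H-chromene-3,7,8-triol | Oc1ccc([C@H]2Oc3c(ccc(O)c3O)[C@H](c3cc4c(c(O)c3O)O[C@H](c3ccc(O)cc3)[C@H](O)[C@@H]4O)[C@H]2O)cc1 | target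

**Step count and risks**

Total step count: 23. Longest linear sequence: 20 steps (steps 1–12, then 16–23).

Steps most likely to fail:

1. Step 22 (key step). Oxidative addition at the doubly ortho-substituted, electron-rich bromide may be too slow, so that protodebromination or decay of the alkoxide takes over. The fallback closes O1u–C2u with inversion instead of the aryl C–O bond. It sets out from 31: Dess–Martin oxidation gives the aryl ketone F1; chelation-controlled reduction with Zn(BH4)2 (Et2O, −20 °C) gives the 1,2-anti alcohol F2, the C2u epimer of 31; n-BuLi (2.2 equiv, THF, −78 °C), then B(OMe)3 and NaOH/H2O2 turn the bromide into the phenol F3; Mitsunobu cyclisation (PPh3, diisopropyl azodicarboxylate, THF, 0 °C) displaces the activated C2u hydroxyl with inversion and comes back to the route at 32.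

2. Step 16. Protodeboronation of the electron-rich ortho-alkoxy boronic acid, competing 1,2-addition to the aldehyde and slow insertion of the hindered enal may leave little conjugate adduct. The fallback replaces catalysis by auxiliary-controlled cuprate addition. It sets out from 20 and 14: Knoevenagel–Doebner condensation of 20 with malonic acid (pyridine, piperidine, 90 °C) gives the E-cinnamic acid F4; its pivaloyl mixed anhydride and the lithium salt of (4R)-4-phenyl-1,3-oxazolidin-2-one give the N-enoyl imide F5; 14 is converted (t-BuLi, THF, −78 °C; MgBr2·OEt2) into the lower-unit arylmagnesium bromide F6; with CuBr·SMe2 (THF, −40 °C) this adds to the chelated s-cis imide from the face away from the phenyl group to give the conjugate adduct F7 with the same C4u configuration; LiBH4 (THF, MeOH) releases the auxiliary and gives the primary alcohol F8; Dess–Martin oxidation comes back to the route at 22.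

3. Step 8. Ionisation at C4 may erode the C4 configuration or lead to elimination instead of clean ether formation. The fallback avoids the carbocation and differentiates the two oxygens by order of introduction. It sets out from 9: i-Pr3SiOTf and 2,6-lutidine (CH2Cl2, 0 °C) give the 3-O-silyl dihydroflavonol F9; NaBH4 (MeOH/THF, 0 °C) gives the 3,4-trans 4-ol F10; NaH and BnBr (DMF, 0 °C) give the 4-O-benzyl 3-O-silyl ether F11; n-Bu4NF (THF, rt) removes the silyl group and comes back to the route at 11.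

Further compounds
F1 | step 22 | (2R,3S)-2-(benzyloxy)-1-[4-(benzyloxy)phenyl]-3-(Ar-u)-3-(Ar-l)propan-1-one | c5ccccc5COc1ccc(C(=O)[C@H](OCc5ccccc5)[C@@H](c3cc4c(c(OCc5ccccc5)c3OCc5ccccc5)O[C@H](c3ccc(OCc5ccccc5)cc3)[C@H](OCc5ccccc5)[C@@H]4OCc5ccccc5)c2ccc(OCc5ccccc5)c(OCc5ccccc5)c2Br)cc1
F2 | step 22 | (1S,2R,3S)-2-(benzyloxy)-1-[4-(benzyloxy)phenyl]-3-(Ar-u)-3-(Ar-l)propan-1-ol (1,2-anti, C1 epimer of 31) | c5ccccc5COc1ccc([C@H](O)[C@H](OCc5ccccc5)[C@@H](c3cc4c(c(OCc5ccccc5)c3OCc5ccccc5)O[C@H](c3ccc(OCc5ccccc5)cc3)[C@H](OCc5ccccc5)[C@@H]4OCc5ccccc5)c2ccc(OCc5ccccc5)c(OCc5ccccc5)c2Br)cc1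
F3 | step 22 | 1,2-anti alcohol with 3,4-bis(benzyloxy)-2-hydroxyphenyl in place of Ar-u (phenol from F2) | c5ccccc5COc1ccc([C@H](O)[C@H](OCc5ccccc5)[C@@H](c3cc4c(c(OCc5ccccc5)c3OCc5ccccc5)O[C@H](c3ccc(OCc5ccccc5)cc3)[C@H](OCc5ccccc5)[C@@H]4OCc5ccccc5)c2ccc(OCc5ccccc5)c(OCc5ccccc5)c2O)cc1
F4 | step 16 | (E)-3-[3,4-bis(benzyloxy)-2-bromophenyl]prop-2-enoic acid | OC(=O)/C=C/c1ccc(OCc2ccccc2)c(OCc2ccccc2)c1Br
F5 | step 16 | (4R)-3-{(E)-3-[3,4-bis(benzyloxy)-2-bromophenyl]prop-2-enoyl}-4-phenyl-1,3-oxazolidin-2-one | O=C(/C=C/c1ccc(OCc2ccccc2)c(OCc2ccccc2)c1Br)N1[C@H](c2ccccc2)COC1=O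
F6 | step 16 | (Ar-l)magnesium bromide | Br[Mg]c3cc4c(c(OCc5ccccc5)c3OCc5ccccc5)O[C@H](c3ccc(OCc5ccccc5)cc3)[C@H](OCc5ccccc5)[C@@H]4OCc5ccccc5
F7 | step 16 | (4R)-3-[(3S)-3-(Ar-u)-3-(Ar-l)propanoyl]-4-phenyl-1,3-oxazolidin-2-one | O=C(C[C@@H](c3cc4c(c(OCc5ccccc5)c3OCc5ccccc5)O[C@H](c3ccc(OCc5ccccc5)cc3)[C@H](OCc5ccccc5)[C@@H]4OCc5ccccc5)c2ccc(OCc5ccccc5)c(OCc5ccccc5)c2Br)N1[C@H](c6ccccc6)COC1=O
F8 | step 16 | (3S)-3-(Ar-u)-3-(Ar-l)propan-1-ol | OCC[C@@H](c3cc4c(c(OCc5ccccc5)c3OCc5ccccc5)O[C@H](c3ccc(OCc5ccccc5)cc3)[C@H](OCc5ccccc5)[C@@H]4OCc5ccccc5)c2ccc(OCc5ccccc5)c(OCc5ccccc5)c2Br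
F9 | step 8 | (2R,3R)-7,8-bis(benzyloxy)-2-[4-(benzyloxy)phenyl]-6-bromo-3-[(triisopropylsilyl)oxy]-2,3-dihydro-4H-chromen-4-one | O=C1[C@H](O[Si](C(C)C)(C(C)C)C(C)C)[C@@H](c2ccc(OCc3ccccc3)cc2)Oc2c1cc(Br)c(OCc1ccccc1)c2OCc1ccccc1
F10 | step 8 | (2R,3S,4R)-7,8-bis(benzyloxy)-2-[4-(benzyloxy)phenyl]-6-bromo-3-[(triisopropylsilyl)oxy]-3,4-dihydro-2H-chromen-4-ol | O[C@H]1[C@H](O[Si](C(C)C)(C(C)C)C(C)C)[C@@H](c2ccc(OCc3ccccc3)cc2)Oc2c1cc(Br)c(OCc1ccccc1)c2OCc1ccccc1
F11 | step 8 | (2R,3S,4R)-4,7,8-tris(benzyloxy)-2-[4-(benzyloxy)phenyl]-6-bromo-3-[(triisopropylsilyl)oxy]-3,4-dihydro-2H-chromene | c1ccccc1CO[C@H]1[C@H](O[Si](C(C)C)(C(C)C)C(C)C)[C@@H](c2ccc(OCc3ccccc3)cc2)Oc2c1cc(Br)c(OCc1ccccc1)c2OCc1ccccc1
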